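## Retrosynthetic overview

1. The acid comes from its allyl ester; the (E)-enoate comes from a C13 methyl ketone by Horner–Wadsworth–Emmons olefination; the two esters come from stepwise acylation of a 6β,7α-diol (O7 first, hindered O6 second).
2. The diol comes from a 6-keto-Δ8 compound: α-face enolate hydroxylation sets C7, then α-face hydride reduction sets C6.
3. The C9 side chain comes from B-alkyl Suzuki coupling of a C8-methyl C9 enol triflate with a masked 3-oxobutyl borane; 5α-H and the C6 oxygen come from α-face hydroboration of a Δ5 olefin.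
4. The Δ5 C9-ketone comes from Wieland–Miescher ketone (gem-dimethylation, Wolff–Kishner); a ketoreductase differentiates its two carbonyls and upgrades the ee.
5. Ring order: ring A is bought (cyclohexanedione); ring B is closed second by an L-proline-catalysed Robinson annulation that sets C10.

Convention used: labdane numbering (ring A = C1–C5, C10; ring B = C5–C10; C17 on C8; side chain C11–C16); β is the face of the C10 methyl. The target is (5S,6S,7S,10S,13E): 5α-H, 6β-OAc, 7α-O-isovaleryl.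

## Route

Step 1
Reactants: 1 2-methylcyclohexane-1,3-dione; 2 methyl vinyl ketone
Product: 3 2-methyl-2-(3-oxobutyl)cyclohexane-1,3-dione
Conditions: H2O, AcOH (cat.), hydroquinone (cat.), 75 °C
Reagents that add atoms: none
Why: Michael addition of the enolised 1,3-diketone to the enone; no stereocenter is formed because the new quaternary carbon carries two identical carbonyl arms.

Step 2
Reactants: 3 2-methyl-2-(3-oxobutyl)cyclohexane-1,3-dione
Product: 4 (S)-Wieland–Miescher ketone [(8aS)-8a-methyl-3,4,8,8a-tetrahydronaphthalene-1,6(2H,7H)-dione]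
Conditions: L-proline (5 mol%), DMSO, rt, 5 d
Reagents that add atoms: none
Why: Hajos–Parrish–Eder–Sauer–Wiechert aldol condensation in which the proline enamine attacks one of the two enantiotopic ring carbonyls through a hydrogen-bonded chair transition state, setting C10 as S (about 70% ee at this stage).

Step 3
Reactants: 4 (S)-Wieland–Miescher ketone
Product: 5 (4aS,5S)-5-hydroxy-4a-methyl-4,4a,5,6,7,8-hexahydronaphthalen-2(3H)-one (9β-OH)
Conditions: ketoreductase (NADPH-dependent alcohol dehydrogenase, screened for the S ketone), NADP+ (cat.), iPrOH (10 vol%), phosphate buffer pH 7, 30 °C, stopped at about 85% conversion; silica chromatography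
Reagents that add atoms: none
Why: Enzymatic carbonyl reduction in which the ketoreductase accepts (S)-4 much faster than (R)-4 and delivers hydride only to the saturated C9 ketone from the face opposite the angular methyl, giving the 9β (S) carbinol with the enone intact and, after removal of unreacted R-enriched ketone, material of >99% ee.

Step 4
Reactants: 5 (4aS,5S)-5-hydroxy-4a-methyl-4,4a,5,6,7,8-hexahydronaphthalen-2(3H)-one
Product: 6 (4aS,5S)-5-(methoxymethoxy)-4a-methyl-4,4a,5,6,7,8-hexahydronaphthalen-2(3H)-one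
Conditions: MOMCl, iPr2NEt, CH2Cl2, 0 → 40 °C
Reagents that add atoms: chloromethyl methyl ether, COCCl
Why: MOM acetal protection under non-enolising amine-base conditions masks the carbinol for the strongly basic steps that follow.

Step 5
Reactants: 6 (4aS,5S)-5-(methoxymethoxy)-4a-methyl-4,4a,5,6,7,8-hexahydronaphthalen-2(3H)-one
Product: 7 (4aS,5S)-5-(methoxymethoxy)-1,1,4a-trimethyl-3,4,4a,5,6,7-hexahydronaphthalen-2(1H)-one (4,4-dimethyl-Δ5-3-ketone)
Conditions: KOtBu (3 eq), t-BuOH/THF, 0 °C; MeI (4 eq), rt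
Reagents that add atoms: iodomethane, CI
Why: Double α-alkylation of the extended enolate at C4 with deconjugation, the classic gem-dimethylation of such an enone that moves the olefin to Δ5.

Step 6
Reactants: 7 (4aS,5S)-5-(methoxymethoxy)-1,1,4a-trimethyl-3,4,4a,5,6,7-hexahydronaphthalen-2(1H)-one
Product: 9 (1S,8aS)-1-(methoxymethoxy)-5,5,8a-trimethyl-1,2,3,5,6,7,8,8a-octahydronaphthalene, via hydrazone 8 (not isolated)
Conditions: N2H4·H2O, diethylene glycol, 130 °C; then KOH, 200 °C
Reagents that add atoms: none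
Why: Wolff–Kishner reduction (Huang-Minlon variant) removes the C3 carbonyl, and the base-stable MOM ether and the Δ5 olefin (locked by quaternary C4) survive.

Step 7
Reactants: 9 (1S,8aS)-1-(methoxymethoxy)-5,5,8a-trimethyl-1,2,3,5,6,7,8,8a-octahydronaphthalene
Product: 10 (1S,8aS)-5,5,8a-trimethyl-1,2,3,5,6,7,8,8a-octahydronaphthalen-1-ol
Conditions: conc. HCl (cat.), MeOH, 45 °C
Reagents that add atoms: none
Why: Acid-catalysed acetal exchange with methanol cleaves the MOM ether.

Step 8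
Reactants: 10 (1S,8aS)-5,5,8a-trimethyl-1,2,3,5,6,7,8,8a-octahydronaphthalen-1-ol
Product: 11 (8aS)-5,5,8a-trimethyl-3,5,6,7,8,8a-hexahydronaphthalen-1(2H)-one
Conditions: Dess–Martin periodinane, CH2Cl2, rt
Reagents that add atoms: none
Why: Dess–Martin oxidation of the secondary alcohol gives the C9 ketone, deliberately erasing the temporary C9 stereocenter.

Step 9
Reactants: 11 (8aS)-5,5,8a-trimethyl-3,5,6,7,8,8a-hexahydronaphthalen-1(2H)-one
Product: 13 (8aS)-2,5,5,8a-tetramethyl-3,5,6,7,8,8a-hexahydronaphthalen-1(2H)-one (C8 epimers), via lithium enolate 12 (not isolated)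
Conditions: LiN(iPr)2 (1.1 eq), THF, −78 °C; MeI, −78 → 0 °C
Reagents that add atoms: iodomethane, CI
Why: Kinetic enolate alkylation in which C8 is the only enolisable position (C10 is quaternary), and the C8 configuration is irrelevant because C8 becomes sp2 in the next step.

Step 10
Reactants: 13 (8aS)-2,5,5,8a-tetramethyl-3,5,6,7,8,8a-hexahydronaphthalen-1(2H)-one
Product: 15 (8aS)-2,5,5,8a-tetramethyl-3,5,6,7,8,8a-hexahydronaphthalen-1-yl trifluoromethanesulfonate, via potassium enolate 14 (not isolated)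
Conditions: KN(SiMe3)2, THF, −78 → 0 °C; PhNTf2, 0 °C → rt
Reagents that add atoms: N-phenylbis(trifluoromethanesulfonimide), O=S(=O)(N(c1ccccc1)S(=O)(=O)C(F)(F)F)C(F)(F)F
Why: Enolate O-sulfonylation in which the only possible enolate gives the tetrasubstituted C8=C9 enol triflate regiospecifically.

Step 11
Reactants: 15 (8aS)-2,5,5,8a-tetramethyl-3,5,6,7,8,8a-hexahydronaphthalen-1-yl trifluoromethanesulfonate
Product: 17 (4S,4aS,8aS)-4-hydroxy-2,5,5,8a-tetramethyl-3,4,4a,5,6,7,8,8a-octahydronaphthalen-1-yl trifluoromethanesulfonate (6α-OH and 5α-H), via alkylborane 16 (not isolated)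
Conditions: BH3·THF (3 eq), THF, 0 °C → rt; then 30% H2O2, 3 M aq NaOAc, 0 °C → rt
Reagents that add atoms: hydrogen peroxide, OO
Why: Brown hydroboration–oxidation adds H and B syn and anti-Markovnikov to the Δ5 olefin from the α face (the β face is blocked by the C10 and 4β methyls), setting 5α-H (trans-decalin, 5S) and 6α-OH, while the electron-poor tetrasubstituted enol triflate is inert and the buffered oxidation spares it.

Step 12
Reactants: 17 (4S,4aS,8aS)-4-hydroxy-2,5,5,8a-tetramethyl-3,4,4a,5,6,7,8,8a-octahydronaphthalen-1-yl trifluoromethanesulfonate; 18 2-methyl-2-vinyl-1,3-dioxolane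
Product: 20 (5S,6S,10S)-13,13-ethylenedioxy-14,15-dinorlabd-8-en-6α-ol, via B-alkyl-9-BBN 19 (not isolated)
Conditions: 18, 9-BBN, THF, 0 °C → rt; then 17, PdCl2(dppf) (10 mol%), AsPh3 (10 mol%), 3 M aq K3PO4, DMF, 60 °C
Reagents that add atoms: none
Why: B-alkyl Suzuki–Miyaura coupling in which 9-BBN hydroborates the vinyl group terminally and the alkylborane couples with the enol triflate without moving the olefin, the free alcohol and the ketal being tolerated.

Step 13
Reactants: 20 (5S,6S,10S)-13,13-ethylenedioxy-14,15-dinorlabd-8-en-6α-ol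
Product: 21 (5S,10S)-13,13-ethylenedioxy-14,15-dinorlabd-8-en-6-one
Conditions: Dess–Martin periodinane, pyridine, CH2Cl2, 0 °C → rt; used at once
Reagents that add atoms: none
Why: Dess–Martin oxidation under buffered neutral conditions gives the β,γ-unsaturated ketone without conjugating the olefin.

Step 14
Reactants: 21 (5S,10S)-13,13-ethylenedioxy-14,15-dinorlabd-8-en-6-one
Product: 23 (5S,7S,10S)-13,13-ethylenedioxy-7α-hydroxy-14,15-dinorlabd-8-en-6-one, via sodium dienolate 22 (not isolated)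
Conditions: NaN(SiMe3)2 (1.05 eq), THF, −78 °C; 2-(phenylsulfonyl)-3-phenyloxaziridine (1.3 eq), −78 °C; AcOH quench at −78 °C; used crude
Reagents that add atoms: 2-(phenylsulfonyl)-3-phenyloxaziridine, O=S(=O)(c1ccccc1)N1OC1c1ccccc1
Why: Davis enolate hydroxylation in which the doubly activated C7–H is removed kinetically and the dienolate is oxidised at its α-carbon from the α face, opposite the C10 and 4β methyls, setting 7α-OH (7S), with the cold acidic quench preventing ketol isomerisation.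

Step 15
Reactants: 23 (5S,7S,10S)-13,13-ethylenedioxy-7α-hydroxy-14,15-dinorlabd-8-en-6-one
Product: 24 (5S,6S,7S,10S)-13,13-ethylenedioxy-14,15-dinorlabd-8-ene-6β,7α-diol
Conditions: NaBH4, MeOH/THF, −40 → 0 °C
Reagents that add atoms: none
Why: Hydride reduction in which borohydride attacks the C6 carbonyl from the open α face (the β face is shielded by two syn-axial methyls), setting the axial 6β-OH (6S) trans to the 7α-OH.

Step 16
Reactants: 24 (5S,6S,7S,10S)-13,13-ethylenedioxy-14,15-dinorlabd-8-ene-6β,7α-diol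
Product: 25 (5S,6S,7S,10S)-13,13-ethylenedioxy-7α-(3-methylbutanoyloxy)-14,15-dinorlabd-8-en-6β-ol
Conditions: 3-methylbutanoic anhydride (1.2 eq), pyridine, DMAP (5 mol%), CH2Cl2, 0 °C
Reagents that add atoms: 3-methylbutanoic anhydride, CC(C)CC(=O)OC(=O)CC(C)C
Why: Chemoselective DMAP-catalysed acylation of the allylic 7α-OH, the 6β-OH being 1,3-diaxial to two methyls and inert under these mild conditions, and the trans-diaxial geometry excluding acyl migration.

Step 17
Reactants: 25 (5S,6S,7S,10S)-13,13-ethylenedioxy-7α-(3-methylbutanoyloxy)-14,15-dinorlabd-8-en-6β-ol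
Product: 26 (5S,6S,7S,10S)-6β-acetoxy-13,13-ethylenedioxy-7α-(3-methylbutanoyloxy)-14,15-dinorlabd-8-ene
Conditions: Ac2O (10 eq), DMAP (2 eq), pyridine, 60 °C
Reagents that add atoms: acetic anhydride, CC(=O)OC(C)=O
Why: Forcing DMAP-catalysed acetylation (nucleophilic acyl transfer) of the hindered axial 6β-OH with the small acetyl group.

Step 18
Reactants: 26 (5S,6S,7S,10S)-6β-acetoxy-13,13-ethylenedioxy-7α-(3-methylbutanoyloxy)-14,15-dinorlabd-8-ene
Product: 27 (5S,6S,7S,10S)-6β-acetoxy-7α-(3-methylbutanoyloxy)-14,15-dinorlabd-8-en-13-one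
Conditions: 1 M HCl, THF, rt
Reagents that add atoms: water, O
Why: Mild acid-catalysed ketal hydrolysis unmasks the C13 methyl ketone without ionising the allylic ester.

Step 19
Reactants: 27 (5S,6S,7S,10S)-6β-acetoxy-7α-(3-methylbutanoyloxy)-14,15-dinorlabd-8-en-13-one; 28 allyl diethylphosphonoacetate
Product: 30 allyl (5S,6S,7S,10S,13E)-6β-acetoxy-7α-(3-methylbutanoyloxy)labda-8,13-dien-15-oate, via sodium phosphonate 29 (not isolated)
Conditions: 28, NaH, THF, 0 °C; then 27, rt → 50 °C; chromatography to remove the Z isomer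
Reagents that add atoms: none
Why: Horner–Wadsworth–Emmons olefination gives mainly the thermodynamically preferred (E)-trisubstituted enoate (about 5:1 E/Z expected), the two hindered ring esters being inert to the stabilised phosphonate anion.

Step 20
Reactants: 30 allyl (5S,6S,7S,10S,13E)-6β-acetoxy-7α-(3-methylbutanoyloxy)labda-8,13-dien-15-oate
Product: 31 (5S,6S,7S,10S,13E)-6β-acetoxy-7α-(3-methylbutanoyloxy)labda-8,13-dien-15-oic acid (CNP0328312.2)
Conditions: Pd(PPh3)4 (5 mol%), morpholine (5 eq), THF, rt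
Reagents that add atoms: none
Why: Tsuji–Trost deallylation in which zerovalent palladium ionises only the unhindered allyl ester and morpholine traps the allyl group, freeing the acid under neutral conditions that leave the acetate, the isovalerate and the hindered ring allylic C–O bond untouched.

## Compound list

1 | 2-methylcyclohexane-1,3-dione | CC1C(=O)CCCC1=O | starting material
2 | methyl vinyl ketone | CC(=O)C=C | starting material
3 | 2-methyl-2-(3-oxobutyl)cyclohexane-1,3-dione | CC(=O)CCC1(C)C(=O)CCCC1=O | intermediate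
4 | (S)-Wieland–Miescher ketone | C[C@]12CCC(=O)C=C1CCCC2=O | intermediate
5 | (4aS,5S)-5-hydroxy-4a-methyl-4,4a,5,6,7,8-hexahydronaphthalen-2(3H)-one | C[C@]12CCC(=O)C=C1CCC[C@@H]2O | intermediate
6 | (4aS,5S)-5-(methoxymethoxy)-4a-methyl-4,4a,5,6,7,8-hexahydronaphthalen-2(3H)-one | C[C@]12CCC(=O)C=C1CCC[C@@H]2OCOC | intermediate
7 | (4aS,5S)-5-(methoxymethoxy)-1,1,4a-trimethyl-3,4,4a,5,6,7-hexahydronaphthalen-2(1H)-one | C[C@]12CCC(=O)C(C)(C)C1=CCC[C@@H]2OCOC | intermediate
8 | hydrazone of 7 | C[C@]12CCC(=NN)C(C)(C)C1=CCC[C@@H]2OCOC | intermediate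
9 | (1S,8aS)-1-(methoxymethoxy)-5,5,8a-trimethyl-1,2,3,5,6,7,8,8a-octahydronaphthalene | C[C@]12CCCC(C)(C)C1=CCC[C@@H]2OCOC | intermediate
10 | (1S,8aS)-5,5,8a-trimethyl-1,2,3,5,6,7,8,8a-octahydronaphthalen-1-ol | C[C@]12CCCC(C)(C)C1=CCC[C@@H]2O | intermediate
11 | (8aS)-5,5,8a-trimethyl-3,5,6,7,8,8a-hexahydronaphthalen-1(2H)-one | C[C@]12CCCC(C)(C)C1=CCCC2=O | intermediate
12 | lithium enolate of 11 | C[C@]12CCCC(C)(C)C1=CCC=C2[O-].[Li+] | intermediate
13 | (8aS)-2,5,5,8a-tetramethyl-3,5,6,7,8,8a-hexahydronaphthalen-1(2H)-one (C8 epimers) | C[C@]12CCCC(C)(C)C1=CCC(C)C2=O | intermediate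
14 | potassium enolate of 13 | C[C@]12CCCC(C)(C)C1=CCC(C)=C2[O-].[K+] | intermediate
15 | (8aS)-2,5,5,8a-tetramethyl-3,5,6,7,8,8a-hexahydronaphthalen-1-yl trifluoromethanesulfonate | C[C@]12CCCC(C)(C)C1=CCC(C)=C2OS(=O)(=O)C(F)(F)F | intermediate
16 | 6α-boryl (RBH2) adduct of 15, 5α-H | C[C@]12CCCC(C)(C)[C@@H]1[C@@H](B)CC(C)=C2OS(=O)(=O)C(F)(F)F | intermediate
17 | (4S,4aS,8aS)-4-hydroxy-2,5,5,8a-tetramethyl-3,4,4a,5,6,7,8,8a-octahydronaphthalen-1-yl trifluoromethanesulfonate | C[C@]12CCCC(C)(C)[C@@H]1[C@@H](O)CC(C)=C2OS(=O)(=O)C(F)(F)F | intermediate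
18 | 2-methyl-2-vinyl-1,3-dioxolane | C=CC1(C)OCCO1 | starting material
19 | 9-[2-(2-methyl-1,3-dioxolan-2-yl)ethyl]-9-borabicyclo[3.3.1]nonane | CC1(CCB2C3CCCC2CCC3)OCCO1 | intermediate
20 | (5S,6S,10S)-13,13-ethylenedioxy-14,15-dinorlabd-8-en-6α-ol | C[C@]12CCCC(C)(C)[C@@H]1[C@@H](O)CC(C)=C2CCC3(C)OCCO3 | intermediate
21 | (5S,10S)-13,13-ethylenedioxy-14,15-dinorlabd-8-en-6-one | C[C@]12CCCC(C)(C)[C@@H]1C(=O)CC(C)=C2CCC3(C)OCCO3 | intermediate
22 | sodium 6,8-dienolate of 21 | C[C@]12CCCC(C)(C)[C@@H]1C([O-])=CC(C)=C2CCC3(C)OCCO3.[Na+] | intermediate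
23 | (5S,7S,10S)-13,13-ethylenedioxy-7α-hydroxy-14,15-dinorlabd-8-en-6-one | C[C@]12CCCC(C)(C)[C@@H]1C(=O)[C@@H](O)C(C)=C2CCC3(C)OCCO3 | intermediate
24 | (5S,6S,7S,10S)-13,13-ethylenedioxy-14,15-dinorlabd-8-ene-6β,7α-diol | C[C@]12CCCC(C)(C)[C@@H]1[C@H](O)[C@@H](O)C(C)=C2CCC3(C)OCCO3 | intermediate
25 | (5S,6S,7S,10S)-13,13-ethylenedioxy-7α-(3-methylbutanoyloxy)-14,15-dinorlabd-8-en-6β-ol | C[C@]12CCCC(C)(C)[C@@H]1[C@H](O)[C@@H](OC(=O)CC(C)C)C(C)=C2CCC3(C)OCCO3 | intermediate
26 | (5S,6S,7S,10S)-6β-acetoxy-13,13-ethylenedioxy-7α-(3-methylbutanoyloxy)-14,15-dinorlabd-8-ene | C[C@]12CCCC(C)(C)[C@@H]1[C@H](OC(C)=O)[C@@H](OC(=O)CC(C)C)C(C)=C2CCC3(C)OCCO3 | intermediate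
27 | (5S,6S,7S,10S)-6β-acetoxy-7α-(3-methylbutanoyloxy)-14,15-dinorlabd-8-en-13-one | C[C@]12CCCC(C)(C)[C@@H]1[C@H](OC(C)=O)[C@@H](OC(=O)CC(C)C)C(C)=C2CCC(C)=O | intermediate
28 | allyl diethylphosphonoacetate | C=CCOC(=O)CP(=O)(OCC)OCC | starting material
29 | sodium salt of the phosphonate carbanion of 28 | C=CCOC(=O)[CH-]P(=O)(OCC)OCC.[Na+] | intermediate
30 | allyl (5S,6S,7S,10S,13E)-6β-acetoxy-7α-(3-methylbutanoyloxy)labda-8,13-dien-15-oate | C[C@]12CCCC(C)(C)[C@@H]1[C@H](OC(C)=O)[C@@H](OC(=O)CC(C)C)C(C)=C2CC/C(C)=C/C(=O)OCC=C | intermediate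
31 | (5S,6S,7S,10S,13E)-6β-acetoxy-7α-(3-methylbutanoyloxy)labda-8,13-dien-15-oic acid | C[C@]12CCCC(C)(C)[C@@H]1[C@H](OC(C)=O)[C@@H](OC(=O)CC(C)C)C(C)=C2CC/C(C)=C/C(=O)O | target

## Summary

Total steps: 20. Longest linear sequence: 20 steps (1 → 31; compounds 2, 18 and 28 are bought and enter directly).

Three steps most likely to fail, each with one fallback:

**Step 11** (hydroboration of the hindered Δ5 olefin next to an enol triflate). The fallback sets out from 9 and returns at 20; it hydroborates before any triflate exists, so forcing conditions and alkaline peroxide can be used. Compound 9 with BH3·SMe2 (THF, 50 °C; then NaOH, H2O2) gives the 6α-hydroxy MOM ether F1. NaH, BnBr and Bu4NI in DMF give the 6α-benzyl ether F2. HCl in MeOH removes the MOM group to give the 9β-alcohol F3. Dess–Martin periodinane gives the C9 ketone F4. LiN(iPr)2 then MeI gives the 8-methyl ketone F5. KN(SiMe3)2 then PhNTf2 gives the enol triflate F6. Coupling with borane 19 under the step 12 conditions gives the benzyl-protected coupling product F7. Na in liquid NH3/THF at −78 °C cleaves the benzyl ether and delivers 20.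

**Step 12** (B-alkyl Suzuki coupling at a tetrasubstituted enol triflate flanked by quaternary C10). The fallback sets out from 17 and returns at 20; it replaces the sp2–sp3 coupling by a Heck reaction and a conjugate reduction. Heck reaction of 17 with methyl vinyl ketone 2 (Pd(OAc)2, PPh3, Et3N, DMF, 70 °C) gives the ionone-type dienone F8. Conjugate reduction of its disubstituted enone olefin with [(Ph3P)CuH]6 (benzene, H2O, rt) gives the saturated methyl ketone F9. Ketalisation (ethylene glycol, PPTS, benzene, Dean–Stark) gives 20.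

**Step 14** (α-hydroxylation of the β,γ-unsaturated ketone: α versus γ attack, and isomerisation of the ketol). The fallback sets out from 21 and returns at 26; it brings in the C7 oxygen by allylic oxidation and sets C7 by inversion. NaBH4 (MeOH, 0 °C, α-face attack) gives the 6β-alcohol F10. Ac2O, DMAP and pyridine at 60 °C give the 6β-acetate F11. Allylic oxidation at C7 (CrO3, 3,5-dimethylpyrazole, CH2Cl2, −20 °C) gives the 8-en-7-one F12. Reduction with NaBH4 and CeCl3·7H2O (MeOH, −78 °C; hydride anti to the axial 6β-acetate) gives the 7β-alcohol F13. Mitsunobu esterification with 3-methylbutanoic acid (PPh3, DIAD, toluene, 0 °C → rt) inverts C7 and gives 26 directly.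

## Further compounds

F1 | step 11 | 6α-hydroxy-9β-(methoxymethoxy)-4,4,10-trimethyl-trans-decalin (5α-H) | C[C@]12CCCC(C)(C)[C@@H]1[C@@H](O)CC[C@@H]2OCOC
F2 | step 11 | 6α-benzyloxy-9β-(methoxymethoxy)-4,4,10-trimethyl-trans-decalin | C[C@]12CCCC(C)(C)[C@@H]1[C@@H](OCc3ccccc3)CC[C@@H]2OCOC
F3 | step 11 | 6α-benzyloxy-4,4,10-trimethyl-trans-decalin-9β-ol | C[C@]12CCCC(C)(C)[C@@H]1[C@@H](OCc3ccccc3)CC[C@@H]2O
F4 | step 11 | 6α-benzyloxy-4,4,10-trimethyl-trans-decalin-9-one | C[C@]12CCCC(C)(C)[C@@H]1[C@@H](OCc3ccccc3)CCC2=O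
F5 | step 11 | 6α-benzyloxy-4,4,8,10-tetramethyl-trans-decalin-9-one (C8 epimers) | C[C@]12CCCC(C)(C)[C@@H]1[C@@H](OCc3ccccc3)CC(C)C2=O
F6 | step 11 | 6α-benzyloxy-4,4,8,10-tetramethyl-trans-octal-8-en-9-yl trifluoromethanesulfonate | C[C@]12CCCC(C)(C)[C@@H]1[C@@H](OCc3ccccc3)CC(C)=C2OS(=O)(=O)C(F)(F)F
F7 | step 11 | 6α-benzyloxy-13,13-ethylenedioxy-14,15-dinorlabd-8-ene | C[C@]12CCCC(C)(C)[C@@H]1[C@@H](OCc3ccccc3)CC(C)=C2CCC4(C)OCCO4
F8 | step 12 | (11E)-6α-hydroxy-14,15-dinorlabda-8,11-dien-13-one | C[C@]12CCCC(C)(C)[C@@H]1[C@@H](O)CC(C)=C2/C=C/C(C)=O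
F9 | step 12 | 6α-hydroxy-14,15-dinorlabd-8-en-13-one | C[C@]12CCCC(C)(C)[C@@H]1[C@@H](O)CC(C)=C2CCC(C)=O
F10 | step 14 | 13,13-ethylenedioxy-14,15-dinorlabd-8-en-6β-ol | C[C@]12CCCC(C)(C)[C@@H]1[C@H](O)CC(C)=C2CCC3(C)OCCO3
F11 | step 14 | 6β-acetoxy-13,13-ethylenedioxy-14,15-dinorlabd-8-ene | C[C@]12CCCC(C)(C)[C@@H]1[C@H](OC(C)=O)CC(C)=C2CCC3(C)OCCO3
F12 | step 14 | 6β-acetoxy-13,13-ethylenedioxy-14,15-dinorlabd-8-en-7-one | C[C@]12CCCC(C)(C)[C@@H]1[C@H](OC(C)=O)C(=O)C(C)=C2CCC3(C)OCCO3
F13 | step 14 | 6β-acetoxy-13,13-ethylenedioxy-14,15-dinorlabd-8-en-7β-ol | C[C@]12CCCC(C)(C)[C@@H]1[C@H](OC(C)=O)[C@H](O)C(C)=C2CCC3(C)OCCO3
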